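## Structural features

The target (C29H28O10) is a constitutionally symmetric dimer: two 7-acetyl-3,6,8-trihydroxy-4,4-dimethylnaphthalen-1(4H)-one units joined through one methylene carbon at C2 and C2'. In each half ring B is a cyclic β-diketone enol (C1 ketone, C3 enol, C2 between them). Its C4 is a quaternary gem-dimethyl carbon that blocks aromatisation. Ring B is fused through C4a–C8a to ring A, a benzene ring with hydroxyls at C6 and C8, an acetyl group at C7 between them, and hydrogen only at C5. There is no stereocentre, so the problem is one of regiochemistry and functional-group tolerance, and every operation must succeed twice in one molecule. The fragile motifs are the methylene-bis(β-diketone enol), which is acidic, cyclodehydrates to a 4H-pyran under acidic dehydrating conditions and can lose the bridge by retro-Michael cleavage in hot base, and the chelated o-hydroxyaryl ketones on an electron-rich resorcinol. The real difficulty is a pentasubstituted ring A of defined pattern next to a quaternary carbon, and keeping the two ring-B oxygens of each half distinguishable while the dione is masked. The key step uses the 1,3 relation of the C6 and C8 oxygens with hydrogen at C5: C8–O comes from a ketene carbonyl, C6–O from the oxygen of an ynol ether, and the C4a=C8a bond of a preformed ring B (hydrogen on C8a) is the vinyl part of a vinylketene.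

## Logic of the disconnections

**24 to 23.** The two enol O–CH3 bonds at C3 and C3' are cut. The free bis-enol would not survive the Lewis-acid acylation before it, so it is unmasked last. The demand is a dealkylation that is not dehydrating: halide attack on the methyl group under boron activation at low temperature.

**23 to 22.** The C7–acetyl bonds are cut. C7 lies between two hydroxyls, while C5, the only other free position, is shielded by the quaternary C4. The gain is that the alkyne of the key step needs no carbon substituent. The forward acylation must tell C7 from C5 and spare the enol ethers.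

**22 to 21.** The two aryl O–Si bonds are cut. The silyl ether is what the annulation delivers, and fluoride removes it without touching anything else.

**21 to 13 and 17.** In each ring A the bonds C5–C6, C7–C8 and C8–C8a are cut, and C4a is returned from C5 to the acyl carbon (retro-Wolff). Both benzene rings disappear, leaving a monocyclic dienone with an acyl side chain and a two-carbon alkyne, two molecules of which are needed. The demands on 13 are a diazoacetyl group on the ring carbon next to the gem-dimethyl carbon, hydrogen on the neighbouring alkene carbon, a masked dione in its cross-conjugated form, and a way to trigger the diazo group alone.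

**17 to 15 to 14.** The O–Si bond and the alkyne π bonds are cut back to the silyl enol ether of a dichlorinated two-carbon aldehyde. This gives a two-step access. The base must eliminate and exchange halogen without attacking silicon.

**13 to 10 and 11 through 12.** The bond between the acyl carbon and the diazo carbon is cut at both ends, so two molecules of 11 are needed for each molecule of 10. The acid is the stable storage form. The acylation must be faster than dipolar cycloaddition to the electron-poor C4a=C8a bond.

**10 to 9 to 7.** The ester O–CH3 bonds and the enol O–CH3 bonds are cut. Direct methylation of the unsymmetrical dione would favour the unhindered C1 oxygen, the wrong isomer. The forward step therefore goes through the doubly O-methylated cation 8, which both isomers share, and relies on hydrolysis at its less hindered end.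

**7 to 5 and 6.** Both C2–CH2 bonds are cut, which halves the molecule. C2 of the free 1,3-dione is the only carbon nucleophile, so the bridge must be made before the dione is masked.

**5 to 4.** The C1–C2 bond is cut (retro-Claisen). The acyclic keto diester needs the ketone-bearing group and the distal ester cis on the double bond.

**4 to 2 and 3, and 2 to 1.** The C4–C4a bond is cut, which sets the quaternary carbon first from two small fragments. The enol ether 2 must be the tetrasubstituted regioisomer only, hence its regiospecific origin in 1.

## Other disconnections considered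

**Alternative 1:** The cut is at C4–C4a in both halves. Forward, a zerovalent palladium catalyst with a bulky trialkylphosphine and a fluoride activator would couple two molecules of methyl 2-bromo-4,6-dimethoxybenzoate A2 with the bis(silyl enol ether) A3 to give the diketo diester A1. A double Dieckmann closure of each chain methylene onto its aryl ester would then form both B rings, with the central chain carbon becoming the bridge.
- In favour: ring A comes with its oxygen pattern, so there is no regiochemical question at C6 and C8 (better than the chosen plan). There are no diazo compounds and no light (better on handling). The sequence is shorter (better on step economy).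
- Against: the coupling must create a quaternary benzylic carbon ortho to an ester on an electron-rich aryl bromide, twice, which is the most congested class of enolate arylation. A3 must be the tetrasubstituted enol ether at both ends, although the chain methylene is the easier position to arylate.
- Comparison: four aryl methyl ethers must be cleaved and C7 acylated late, which is the same problem as in the chosen plan (equal). The chosen cascade is sterically undemanding and fixes its own regiochemistry, at the price of more steps.

**Alternative 2:** The cut is at the four C4–CH3 bonds. Forward, the bis(naphthalenediol) A5 would be C-methylated twice at each C4 with an electrophilic methyl source and base, dearomatising both B rings to the enolone A4.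
- In favour: it is the shortest route and follows the likely biosynthesis, and A5 should be easy to assemble. On step economy and simplicity of intermediates it is better than the chosen plan.
- Against: the naphtholate is ambident. O-methylation competes, and C2, although substituted, lies between two oxygens and remains the most nucleophilic carbon; methylation there would give a blocked 2,2-disubstituted dione. Exactly four C-methylations at the right carbons are needed with no internal control element, and A5 is air-sensitive.
- Comparison: the chosen plan sets the quaternary carbon unambiguously in its second step. Both need the same late C7 acetylation and ether cleavage (equal).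

**Alternative 3:** The cut is at C1–C2 and C3–C4 of both B rings. Forward, two molecules of the benzocyclobutenone A7 would open on heating to o-quinoid vinylketenes that add across the two ynol ether units of the skipped diyne A8 to give A6.
- In favour: both B rings, the bridge and the ring-B regiochemistry arise in one thermal operation, without diazo compounds or light. On convergence and step count it is equal to or better than the chosen plan.
- Against: an o-quinoid ketene with a dimethylmethylene terminus has a unimolecular escape, a 1,5-hydrogen shift from a methyl group, which must be outrun twice. A8 has a doubly propargylic, acidic methylene and should isomerise readily. A7 needs a regiocontrolled synthesis of its own.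
- Comparison: mechanistically it is the mirror image of the chosen plan (ketene plus ynol ether building ring B on ring A). The chosen vinylketene has no such escape and its alkyne partner is simple. Ether cleavage and C7 acetylation remain (equal).

Key step: step 10

**Remarks on the chemistry**

- Ring positions C1 to C8a follow the naphthalen-1(4H)-one numbering of each half and are also used for the precursors.
- Locant of the precursor: in 13 the diazoacetyl group must stand at position 4 of each cyclohexa-1,4-dien-1-yl ring, next to the gem-dimethyl carbon (the future C4a). The 5-(diazoacetyl) isomer would place the new hydroxyl peri to the gem-dimethyl group.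
- Bond count of the key step: per ring the cascade makes C5–C6, C7–C8 and C8–C8a (six bonds in all). The Wolff shift also makes C4a–C5 at the expense of the C4a–acyl bond.
- Stoichiometry: a figure in equivalents on a Reactants line is the number of molecules of that compound that one molecule of product contains; the amounts charged stand on the Conditions line.
- Improvements in the design of the route to and from the precursor:
  - The C3 enol ether is made through cation 8, because direct O-methylation would favour the C1 oxygen.
  - The tertiary nucleophile is made regiospecifically from 1.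
  - The final unmasking is a cold boron-halide dealkylation, not a hot aqueous acid hydrolysis.
- Assumptions: 1, 3, 6 (37% aqueous), 11 (2 M in hexanes) and anhydrous 14 are bought. 5 and 7 are written as one enol tautomer.

## Route

Step 1
Reactants: 1 3-bromo-3-methylbutan-2-one
Product: 2 2-methyl-3-(trimethylsilyloxy)but-2-ene
Conditions: Zn dust (1.5 equiv), Me3SiCl (1.5 equiv), MeCN, 20 °C
Reagents that add atoms: chlorotrimethylsilane, C[Si](C)(C)Cl
Why: Reformatsky-type zinc insertion into the tertiary C–Br bond gives the zinc enolate at the carbon that carried bromine, and O-silylation fixes the tetrasubstituted enol ether free of its terminal regioisomer (reductive silylation of an α-halo ketone).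

Step 2
Reactants: 2 2-methyl-3-(trimethylsilyloxy)but-2-ene; 3 dimethyl acetylenedicarboxylate
Product: 4 dimethyl (2E)-2-(2-methyl-3-oxobutan-2-yl)but-2-enedioate
Conditions: TiCl4 (1.0 equiv), CH2Cl2, −78 °C; aq. NaHCO3
Reagents that add atoms: none
Why: Mukaiyama–Michael addition of the Me2C= carbon of 2 to the TiCl4-activated alkynoate forms the quaternary C4–C4a bond; protonation of the titanium allenoate from the side away from the tert-alkyl group should give the E isomer (new group cis to the distal ester), and any cyclobutene formed by closure of the zwitterion reopens by retro-aldol cleavage on work-up to the same keto diester.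

Step 3
Reactants: 4 dimethyl (2E)-2-(2-methyl-3-oxobutan-2-yl)but-2-enedioate
Product: 5 methyl 3-hydroxy-6,6-dimethyl-5-oxocyclohexa-1,3-diene-1-carboxylate
Conditions: KOt-Bu (2.2 equiv), THF, 0 °C to 20 °C; 1 M HCl
Reagents that add atoms: none
Why: Dieckmann condensation: the methyl ketone, the only enolisable site, attacks the cis-disposed distal ester (C1–C2) and deprotonation of the 1,3-dione drives the closure; the hindered alkoxide avoids retro-Claisen loss of the acetyl group, the released methoxide equilibrates any Z isomer by reversible conjugate addition, and five-ring closure onto the proximal ester, which would give a cyclopentane-1,3-dione with an exocyclic alkylidene, should be much slower than six-ring closure.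

Step 4
Reactants: 5 methyl 3-hydroxy-6,6-dimethyl-5-oxocyclohexa-1,3-diene-1-carboxylate (2 equiv); 6 formaldehyde
Product: 7 dimethyl 4,4'-methylenebis(3-hydroxy-6,6-dimethyl-5-oxocyclohexa-1,3-diene-1-carboxylate)
Conditions: 37% aq. CH2O (0.5 equiv), EtOH/H2O, 20 °C
Reagents that add atoms: none
Why: Knoevenagel condensation of one dione with formaldehyde and Michael addition of a second dione to the 2-methylene trione, the classical formation of methylenebis(1,3-diones); C2 is the only carbon acid and half an equivalent of aldehyde prevents further reaction.

Step 5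
Reactants: 7 dimethyl 4,4'-methylenebis(3-hydroxy-6,6-dimethyl-5-oxocyclohexa-1,3-diene-1-carboxylate)
Product: 9 dimethyl 4,4'-methylenebis(5-methoxy-6,6-dimethyl-3-oxocyclohexa-1,4-diene-1-carboxylate), via bis(1,3-dimethoxyallyl) dication bis(tetrafluoroborate) 8 (not isolated)
Conditions: Me3OBF4 (6 equiv), 1,8-bis(dimethylamino)naphthalene (2.2 equiv), CH2Cl2, 0 °C to 20 °C; then sat. aq. NaHCO3, 0 °C
Reagents that add atoms: trimethyloxonium tetrafluoroborate, C[O+](C)C.F[B-](F)(F)F; water, O
Why: O-alkylation of a 1,3-dione and then of the carbonyl oxygen of the vinylogous ester by a trialkyloxonium salt gives the 1,3-dimethoxyallyl cation, the same from either enol ether regioisomer; water should then add to the less hindered terminus C1 (C3 is neopentyl and C1 carries the electron-poor vinyl group), and loss of methanol leaves the C1 ketone and the C3 methyl ether.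

Step 6
Reactants: 9 dimethyl 4,4'-methylenebis(5-methoxy-6,6-dimethyl-3-oxocyclohexa-1,4-diene-1-carboxylate)
Product: 10 4,4'-methylenebis(5-methoxy-6,6-dimethyl-3-oxocyclohexa-1,4-diene-1-carboxylic acid)
Conditions: LiOH·H2O (6 equiv), THF/H2O 3:1, 0 °C to 20 °C; 1 M HCl to pH 3
Reagents that add atoms: lithium hydroxide, [Li+].[OH-]
Why: Saponification by acyl–oxygen cleavage of the two conjugated methyl esters; the enol ether carbon C3 is neopentyl and the C1 ketone has no α-hydrogen, so other additions of hydroxide are reversible and unproductive.

Step 7
Reactants: 10 4,4'-methylenebis(5-methoxy-6,6-dimethyl-3-oxocyclohexa-1,4-diene-1-carboxylic acid); 11 (trimethylsilyl)diazomethane (2 equiv)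
Product: 13 bis[4-(2-diazoacetyl)-2-methoxy-3,3-dimethyl-6-oxocyclohexa-1,4-dien-1-yl]methane, via bis(acid chloride) 12 (not isolated)
Conditions: 1-chloro-N,N,2-trimethylprop-1-en-1-amine (2.4 equiv), CH2Cl2, 0 °C to 20 °C, concentrate; 11 (5 equiv), THF/MeCN 1:1, 0 °C to 20 °C, dark
Reagents that add atoms: none
Why: The chloroenamine makes the acid chloride under neutral conditions that spare the enol ethers, and each of the two acid chlorides then acylates one molecule of the silyl diazoalkane (diazoketone stage of the Arndt–Eistert sequence, silyl variant), silicon leaving to chloride, so that two molecules of 11 supply the two diazomethine carbons and the four nitrogen atoms of 13. The excess reagent scavenges any HCl, and the trisubstituted C4a=C8a bond next to a quaternary carbon should keep dipolar cycloaddition slow.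

Step 8
Reactants: 14 dichloroacetaldehyde
Product: 15 (2,2-dichloroethenyloxy)tri(propan-2-yl)silane
Conditions: i-Pr3SiOSO2CF3 (1.1 equiv), Et3N (1.5 equiv), CH2Cl2, −20 °C to 0 °C
Reagents that add atoms: triisopropylsilyl trifluoromethanesulfonate, CC(C)[Si](C(C)C)(C(C)C)OS(=O)(=O)C(F)(F)F
Why: Soft enolisation: O-silylation of the aldehyde makes the α-hydrogen, already acidified by two chlorines, removable by the amine, giving the silyl enol ether; the β-carbon carries two identical substituents, so no alkene geometry arises.

Step 9
Reactants: 15 (2,2-dichloroethenyloxy)tri(propan-2-yl)silane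
Product: 17 (triisopropylsilyloxy)acetylene, via lithium (triisopropylsilyloxy)acetylide 16 (not isolated)
Conditions: n-BuLi (2.1 equiv), Et2O, −78 °C to −40 °C; H2O, −78 °C; distillation
Reagents that add atoms: none
Why: Proposed new method: the first equivalent of base should remove the vinylic hydrogen next to oxygen and expel chloride to give the chloroalkyne (or exchange a chlorine and trigger a Fritsch–Buttenberg–Wiechell hydrogen shift), the second exchanges the remaining chlorine to give 16, and water protonates it; the closest known reaction type is the conversion of dihalovinyl alkyl ethers into lithium alkoxyacetylides with n-BuLi, and the bulky silyl group should shield silicon from the base and cannot migrate across the linear acetylide.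

Step 10
Reactants: 13 bis[4-(2-diazoacetyl)-2-methoxy-3,3-dimethyl-6-oxocyclohexa-1,4-dien-1-yl]methane; 17 (triisopropylsilyloxy)acetylene (2 equiv)
Product: 21 bis[8-hydroxy-3-methoxy-4,4-dimethyl-1-oxo-6-(triisopropylsilyloxy)-1,4-dihydronaphthalen-2-yl]methane, via bis(vinylketene) 18 (not isolated), via bis(siloxycyclobutenone) 19 (not isolated), via bis(dienylketene) 20 (not isolated)
Conditions: 17 (5 equiv), 450 nm LEDs, degassed ClCH2CH2Cl (0.01 M), 20 °C; then 80 °C, dark
Reagents that add atoms: none
Why: Excitation of the diazo chromophore expels N2 and triggers the Wolff 1,2-shift, in which C4a moves from the acyl carbon to the diazo carbon (C4a–C5) and leaves a vinylketene whose ketene carbon is the future C8. At room temperature the electron-rich alkyne captures each ketene in a [2+2] cycloaddition in which the terminal carbon of 17 (C7) bonds to the ketene carbon and the oxygen-bearing carbon (C6) bonds to C5, one molecule of 17 per ketene. Heating opens the 4-vinyl-3-siloxycyclobutenone by reversible conrotatory four-electron cleavage of the C5–C8 bond, and the dienylketene with C4a and C7 cis closes ring A by disrotatory six-electron electrocyclisation between C8 and C8a; enolisation of the cyclohexadienone, whose C8a–H lies between two carbonyls, gives the C8 phenol. This is the second-generation Danheiser benzannulation of α-diazo ketones with siloxyalkynes, run at both ends of one molecule. No stereocentre is formed; the cyclobutenone carbons are stereogenic only transiently. The selectivities needed are the orientation of the [2+2] step, secured by the polarisation of the ynol ether against the ketene, and excitation of the diazo group alone, secured by the long wavelength and by the cross-conjugated form of the ring-B dienone. The new C8 hydroxyl is chelated to the C1 ketone, which with dilution and excess 17 should suppress capture of remaining ketene by phenol.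

Step 11
Reactants: 21 bis[8-hydroxy-3-methoxy-4,4-dimethyl-1-oxo-6-(triisopropylsilyloxy)-1,4-dihydronaphthalen-2-yl]methane
Product: 22 bis(6,8-dihydroxy-3-methoxy-4,4-dimethyl-1-oxo-1,4-dihydronaphthalen-2-yl)methane
Conditions: Bu4NF (2.2 equiv), AcOH (2.2 equiv), THF, 0 °C
Reagents that add atoms: none
Why: Fluoride cleaves the aryl silyl ethers through pentacoordinate silicon; the acetic acid buffer keeps the resorcinol from standing as an oxidisable phenoxide and leaves the enol ethers untouched.

Step 12
Reactants: 22 bis(6,8-dihydroxy-3-methoxy-4,4-dimethyl-1-oxo-1,4-dihydronaphthalen-2-yl)methane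
Product: 23 bis(7-acetyl-6,8-dihydroxy-3-methoxy-4,4-dimethyl-1-oxo-1,4-dihydronaphthalen-2-yl)methane
Conditions: Ac2O (3 equiv), BF3·OEt2 (10 equiv), ClCH2CH2Cl, 20 °C to 60 °C; then MeOH/H2O, NaHCO3, 40 °C
Reagents that add atoms: acetic anhydride, CC(=O)OC(C)=O
Why: Friedel–Crafts acylation through O-acetylation and boron-mediated Fries shift; C7 is ortho to both hydroxyls and its ketone gains chelation, whereas C5 is shielded by the adjacent quaternary C4, and the methanolic work-up cleaves boron–oxygen bonds and any remaining aryl acetate.

Step 13
Reactants: 23 bis(7-acetyl-6,8-dihydroxy-3-methoxy-4,4-dimethyl-1-oxo-1,4-dihydronaphthalen-2-yl)methane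
Product: 24 bis(7-acetyl-3,6,8-trihydroxy-4,4-dimethyl-1-oxo-1,4-dihydronaphthalen-2-yl)methane
Conditions: BBr3 (8 equiv), CH2Cl2, −78 °C to 0 °C; MeOH then H2O, 0 °C
Reagents that add atoms: none
Why: Lewis-acid dealkylation of a vinylogous methyl ester: boron bound at the chelated C1 carbonyl turns ring B into a 3-methoxy oxocarbenium ion and bromide attacks the methyl group, relieving the crowding at C3; the cold, non-aqueous conditions and cold quench should avoid cyclodehydration of the bis-enol to a 4H-pyran, and no other ether is present.

## Compound list

1 | 3-bromo-3-methylbutan-2-one | CC(=O)C(C)(C)Br | starting material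
2 | 2-methyl-3-(trimethylsilyloxy)but-2-ene | CC(C)=C(C)O[Si](C)(C)C | intermediate
3 | dimethyl acetylenedicarboxylate | COC(=O)C#CC(=O)OC | starting material
4 | dimethyl (2E)-2-(2-methyl-3-oxobutan-2-yl)but-2-enedioate | CC(=O)C(C)(C)/C(C(=O)OC)=C\C(=O)OC | intermediate
5 | methyl 3-hydroxy-6,6-dimethyl-5-oxocyclohexa-1,3-diene-1-carboxylate (enol of the 3,5-dione) | COC(=O)C1=CC(O)=CC(=O)C1(C)C | intermediate
6 | formaldehyde | C=O | starting material
7 | dimethyl 4,4'-methylenebis(3-hydroxy-6,6-dimethyl-5-oxocyclohexa-1,3-diene-1-carboxylate) | COC(=O)C1=CC(O)=C(CC2=C(O)C=C(C(=O)OC)C(C)(C)C2=O)C(=O)C1(C)C | intermediate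
8 | 4,4'-methylenebis[3,5-dimethoxy-1-(methoxycarbonyl)-6,6-dimethylcyclohexa-1,4-dien-3-ylium] bis(tetrafluoroborate) (formed in situ) | COC(=O)C1=CC(=[O+]C)C(CC2=C(OC)C(C)(C)C(C(=O)OC)=CC2=[O+]C)=C(OC)C1(C)C.F[B-](F)(F)F.F[B-](F)(F)F | intermediate
9 | dimethyl 4,4'-methylenebis(5-methoxy-6,6-dimethyl-3-oxocyclohexa-1,4-diene-1-carboxylate) | COC1=C(CC2=C(OC)C(C)(C)C(C(=O)OC)=CC2=O)C(=O)C=C(C(=O)OC)C1(C)C | intermediate
10 | 4,4'-methylenebis(5-methoxy-6,6-dimethyl-3-oxocyclohexa-1,4-diene-1-carboxylic acid) | COC1=C(CC2=C(OC)C(C)(C)C(C(=O)O)=CC2=O)C(=O)C=C(C(=O)O)C1(C)C | intermediate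
11 | (trimethylsilyl)diazomethane | C[Si](C)(C)C=[N+]=[N-] | starting material
12 | 4,4'-methylenebis(5-methoxy-6,6-dimethyl-3-oxocyclohexa-1,4-diene-1-carbonyl chloride) (formed in situ) | COC1=C(CC2=C(OC)C(C)(C)C(C(=O)Cl)=CC2=O)C(=O)C=C(C(=O)Cl)C1(C)C | intermediate
13 | bis[4-(2-diazoacetyl)-2-methoxy-3,3-dimethyl-6-oxocyclohexa-1,4-dien-1-yl]methane | COC1=C(CC2=C(OC)C(C)(C)C(C(=O)C=[N+]=[N-])=CC2=O)C(=O)C=C(C(=O)C=[N+]=[N-])C1(C)C | intermediate
14 | dichloroacetaldehyde | O=CC(Cl)Cl | starting material
15 | (2,2-dichloroethenyloxy)tri(propan-2-yl)silane | ClC(Cl)=CO[Si](C(C)C)(C(C)C)C(C)C | intermediate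
16 | lithium (triisopropylsilyloxy)acetylide (formed in situ) | [Li]C#CO[Si](C(C)C)(C(C)C)C(C)C | intermediate
17 | (triisopropylsilyloxy)acetylene | C#CO[Si](C(C)C)(C(C)C)C(C)C | intermediate
18 | bis[2-methoxy-3,3-dimethyl-6-oxo-4-(2-oxoethenyl)cyclohexa-1,4-dien-1-yl]methane (formed in situ) | COC1=C(CC2=C(OC)C(C)(C)C(C=C=O)=CC2=O)C(=O)C=C(C=C=O)C1(C)C | intermediate
19 | bis{2-methoxy-3,3-dimethyl-6-oxo-4-[4-oxo-2-(triisopropylsilyloxy)cyclobut-2-en-1-yl]cyclohexa-1,4-dien-1-yl}methane (formed in situ, ring carbons C5 unspecified) | COC1=C(CC2=C(OC)C(C)(C)C(C3C(=O)C=C3O[Si](C(C)C)(C(C)C)C(C)C)=CC2=O)C(=O)C=C(C2C(=O)C=C2O[Si](C(C)C)(C(C)C)C(C)C)C1(C)C | intermediate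
20 | bis{2-methoxy-3,3-dimethyl-6-oxo-4-[(1E)-4-oxo-2-(triisopropylsilyloxy)buta-1,3-dien-1-yl]cyclohexa-1,4-dien-1-yl}methane (formed in situ) | COC1=C(CC2=C(OC)C(C)(C)C(/C=C(O[Si](C(C)C)(C(C)C)C(C)C)\C=C=O)=CC2=O)C(=O)C=C(/C=C(O[Si](C(C)C)(C(C)C)C(C)C)\C=C=O)C1(C)C | intermediate
21 | bis[8-hydroxy-3-methoxy-4,4-dimethyl-1-oxo-6-(triisopropylsilyloxy)-1,4-dihydronaphthalen-2-yl]methane | COC1=C(CC2=C(OC)C(C)(C)c3cc(O[Si](C(C)C)(C(C)C)C(C)C)cc(O)c3C2=O)C(=O)c2c(O)cc(O[Si](C(C)C)(C(C)C)C(C)C)cc2C1(C)C | intermediate
22 | bis(6,8-dihydroxy-3-methoxy-4,4-dimethyl-1-oxo-1,4-dihydronaphthalen-2-yl)methane | COC1=C(CC2=C(OC)C(C)(C)c3cc(O)cc(O)c3C2=O)C(=O)c2c(O)cc(O)cc2C1(C)C | intermediate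
23 | bis(7-acetyl-6,8-dihydroxy-3-methoxy-4,4-dimethyl-1-oxo-1,4-dihydronaphthalen-2-yl)methane | COC1=C(CC2=C(OC)C(C)(C)c3cc(O)c(C(C)=O)c(O)c3C2=O)C(=O)c2c(O)c(C(C)=O)c(O)cc2C1(C)C | intermediate
24 | bis(7-acetyl-3,6,8-trihydroxy-4,4-dimethyl-1-oxo-1,4-dihydronaphthalen-2-yl)methane | CC(=O)c1c(O)cc2c(c1O)C(=O)C(CC1=C(O)C(C)(C)c3cc(O)c(C(C)=O)c(O)c3C1=O)=C(O)C2(C)C | target

## Step count and least certain steps

Total: 13 steps. Longest linear sequence: 11 steps (steps 1 to 7 and 10 to 13). The alkyne branch is steps 8 and 9.

**Step 9 (proposed new method).** The most likely failure is attack of the organolithium at silicon, or isomerisation of the terminal siloxyalkyne to a silylketene on isolation, because a silyl enol ether has not been taken through this elimination. The fallback uses known chemistry and replaces the reagent by commercial ethoxyacetylene. Starting from 13 under the conditions of step 10, it should give bis(6-ethoxy-8-hydroxy-3-methoxy-4,4-dimethyl-1-oxo-1,4-dihydronaphthalen-2-yl)methane F1. Acylation as in step 12 should give bis(7-acetyl-6-ethoxy-8-hydroxy-3-methoxy-4,4-dimethyl-1-oxo-1,4-dihydronaphthalen-2-yl)methane F2, in which each ethyl ether is ortho to the new ketone. BBr3 should then cleave the chelated ethyl ethers and the enol methyl ethers in one operation, and the route is rejoined at 24.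

**Step 10 (key step).** The most likely failure is an incomplete second annulation, with capture of the remaining ketene by the phenol of the half that reacted first, or a competing photoreaction of the ring-B dienone, because two cascades must run to completion in one molecule. The fallback annulates before dimerising and sets out from 5. The operations of steps 5 to 7 on the monomer should give methyl 5-methoxy-6,6-dimethyl-3-oxocyclohexa-1,4-diene-1-carboxylate F3, then 5-methoxy-6,6-dimethyl-3-oxocyclohexa-1,4-diene-1-carboxylic acid F4, then 5-(2-diazoacetyl)-3-methoxy-4,4-dimethylcyclohexa-2,5-dien-1-one F5. A single benzannulation with 17 should give 8-hydroxy-3-methoxy-4,4-dimethyl-6-(triisopropylsilyloxy)naphthalen-1(4H)-one F6, and fluoride should then give 6,8-dihydroxy-3-methoxy-4,4-dimethylnaphthalen-1(4H)-one F7. Acylation as in step 12 should give 7-acetyl-6,8-dihydroxy-3-methoxy-4,4-dimethylnaphthalen-1(4H)-one F8, and BBr3 should give 7-acetyl-3,6,8-trihydroxy-4,4-dimethylnaphthalen-1(4H)-one F9. The bridge is installed last with 6 (0.5 equiv) as in step 4, C2 of the free dione being far more nucleophilic than C5, and the route is rejoined at 24.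

**Step 5.** The most likely failure is loss of regiocontrol: water adding at the hindered end of the cation, or an incomplete second methylation that leaves the isomeric enol ether, because the selectivity rests on steric differentiation alone. The fallback directs the methyl group with silicon and sets out from 7. The bulky silyl triflate with Et3N should silylate only the unhindered C1 oxygens to give dimethyl 4,4'-methylenebis[6,6-dimethyl-5-oxo-3-(triisopropylsilyloxy)cyclohexa-1,3-diene-1-carboxylate] F10. Methyl trifluoromethanesulfonate then methylates the one remaining carbonyl oxygen (C3) and CsF removes silicon, which can only unmask C1. The route is rejoined at 9.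

**Step 2.** The most likely failure is diversion of the zwitterion into cycloaddition or ene pathways, or polymerisation of 3, because a tetrasubstituted enol ether meets a very reactive acceptor. The fallback is an anionic tandem process from 2. MeLi cleaves the silyl ether to lithium 3-methylbut-2-en-2-olate F11 regiospecifically; addition of 3 at −78 °C and warming should let conjugate addition, proton relay to the methyl ketone and ring closure follow in one flask, with the released methoxide equilibrating the alkene geometry. The route is rejoined at 5.

**Step 7.** The most likely failure is 1,3-dipolar cycloaddition of the diazoalkane to the C4a=C8a bond, which two carbonyl groups activate, or addition of HCl to the diazoketone. The fallback replaces acylation by diazo transfer and sets out from 12. MeZnCl with Pd(PPh3)4 (Negishi acylation) should give bis(4-acetyl-2-methoxy-3,3-dimethyl-6-oxocyclohexa-1,4-dien-1-yl)methane F12. LiN(SiMe3)2 followed by 2,2,2-trifluoroethyl trifluoroacetate gives bis[2-methoxy-3,3-dimethyl-6-oxo-4-(4,4,4-trifluoro-3-oxobutanoyl)cyclohexa-1,4-dien-1-yl]methane F13. Methanesulfonyl azide with Et3N and water transfers the diazo group with loss of the trifluoroacetyl group, and the route is rejoined at 13.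

**Step 12.** The most likely failure is acylation at C5, or Lewis-acid loss of the enol methyl ethers followed by cyclodehydration to the pyran, because the ring is deactivated by the C1 ketone and needs forcing conditions. The fallback is halogenation and cross-coupling from 22. N-Iodosuccinimide should give bis(6,8-dihydroxy-7-iodo-3-methoxy-4,4-dimethyl-1-oxo-1,4-dihydronaphthalen-2-yl)methane F14. Stille coupling with tributyl(1-ethoxyethenyl)stannane and Pd(PPh3)4 gives bis[7-(1-ethoxyethenyl)-6,8-dihydroxy-3-methoxy-4,4-dimethyl-1-oxo-1,4-dihydronaphthalen-2-yl]methane F15. Dilute aqueous acid hydrolyses the aryl enol ethers to the acetyl groups, and the route is rejoined at 23.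

## Further compounds

F1 | step 9 | bis(6-ethoxy-8-hydroxy-3-methoxy-4,4-dimethyl-1-oxo-1,4-dihydronaphthalen-2-yl)methane | COC1=C(CC2=C(OC)C(C)(C)c3cc(OCC)cc(O)c3C2=O)C(=O)c2c(O)cc(OCC)cc2C1(C)C
F2 | step 9 | bis(7-acetyl-6-ethoxy-8-hydroxy-3-methoxy-4,4-dimethyl-1-oxo-1,4-dihydronaphthalen-2-yl)methane | COC1=C(CC2=C(OC)C(C)(C)c3cc(OCC)c(C(C)=O)c(O)c3C2=O)C(=O)c2c(O)c(C(C)=O)c(OCC)cc2C1(C)C
F3 | step 10 | methyl 5-methoxy-6,6-dimethyl-3-oxocyclohexa-1,4-diene-1-carboxylate | COC(=O)C1=CC(=O)C=C(OC)C1(C)C
F4 | step 10 | 5-methoxy-6,6-dimethyl-3-oxocyclohexa-1,4-diene-1-carboxylic acid | COC1=CC(=O)C=C(C(=O)O)C1(C)C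
F5 | step 10 | 5-(2-diazoacetyl)-3-methoxy-4,4-dimethylcyclohexa-2,5-dien-1-one | COC1=CC(=O)C=C(C(=O)C=[N+]=[N-])C1(C)C
F6 | step 10 | 8-hydroxy-3-methoxy-4,4-dimethyl-6-(triisopropylsilyloxy)naphthalen-1(4H)-one | COC1=CC(=O)c2c(O)cc(O[Si](C(C)C)(C(C)C)C(C)C)cc2C1(C)C
F7 | step 10 | 6,8-dihydroxy-3-methoxy-4,4-dimethylnaphthalen-1(4H)-one | COC1=CC(=O)c2c(O)cc(O)cc2C1(C)C
F8 | step 10 | 7-acetyl-6,8-dihydroxy-3-methoxy-4,4-dimethylnaphthalen-1(4H)-one | COC1=CC(=O)c2c(O)c(C(C)=O)c(O)cc2C1(C)C
F9 | step 10 | 7-acetyl-3,6,8-trihydroxy-4,4-dimethylnaphthalen-1(4H)-one | CC(=O)c1c(O)cc2c(c1O)C(=O)C=C(O)C2(C)C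
F10 | step 5 | dimethyl 4,4'-methylenebis[6,6-dimethyl-5-oxo-3-(triisopropylsilyloxy)cyclohexa-1,3-diene-1-carboxylate] | COC(=O)C1=CC(O[Si](C(C)C)(C(C)C)C(C)C)=C(CC2=C(O[Si](C(C)C)(C(C)C)C(C)C)C=C(C(=O)OC)C(C)(C)C2=O)C(=O)C1(C)C
F11 | step 2 | lithium 3-methylbut-2-en-2-olate | CC(C)=C(C)O[Li]
F12 | step 7 | bis(4-acetyl-2-methoxy-3,3-dimethyl-6-oxocyclohexa-1,4-dien-1-yl)methane | COC1=C(CC2=C(OC)C(C)(C)C(C(C)=O)=CC2=O)C(=O)C=C(C(C)=O)C1(C)C
F13 | step 7 | bis[2-methoxy-3,3-dimethyl-6-oxo-4-(4,4,4-trifluoro-3-oxobutanoyl)cyclohexa-1,4-dien-1-yl]methane | COC1=C(CC2=C(OC)C(C)(C)C(C(=O)CC(=O)C(F)(F)F)=CC2=O)C(=O)C=C(C(=O)CC(=O)C(F)(F)F)C1(C)C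
F14 | step 12 | bis(6,8-dihydroxy-7-iodo-3-methoxy-4,4-dimethyl-1-oxo-1,4-dihydronaphthalen-2-yl)methane | COC1=C(CC2=C(OC)C(C)(C)c3cc(O)c(I)c(O)c3C2=O)C(=O)c2c(O)c(I)c(O)cc2C1(C)C
F15 | step 12 | bis[7-(1-ethoxyethenyl)-6,8-dihydroxy-3-methoxy-4,4-dimethyl-1-oxo-1,4-dihydronaphthalen-2-yl]methane | COC1=C(CC2=C(OC)C(C)(C)c3cc(O)c(C(=C)OCC)c(O)c3C2=O)C(=O)c2c(O)c(C(=C)OCC)c(O)cc2C1(C)C
A1 | alternative 1 | dimethyl 2,2'-(2,8-dimethyl-3,7-dioxononane-2,8-diyl)bis(4,6-dimethoxybenzoate) | COC(=O)c1c(OC)cc(OC)cc1C(C)(C)C(=O)CCCC(=O)C(C)(C)c1cc(OC)cc(OC)c1C(=O)OC
A2 | alternative 1 | methyl 2-bromo-4,6-dimethoxybenzoate | COC(=O)c1c(Br)cc(OC)cc1OC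
A3 | alternative 1 | 2,8-dimethyl-3,7-bis(trimethylsilyloxy)nona-2,7-diene | CC(C)=C(CCCC(=C(C)C)O[Si](C)(C)C)O[Si](C)(C)C
A4 | alternative 2 | bis(3-hydroxy-6,8-dimethoxy-4,4-dimethyl-1-oxo-1,4-dihydronaphthalen-2-yl)methane | COc1cc(OC)c2c(c1)C(C)(C)C(O)=C(CC1=C(O)C(C)(C)c3cc(OC)cc(OC)c3C1=O)C2=O
A5 | alternative 2 | bis(1,3-dihydroxy-6,8-dimethoxynaphthalen-2-yl)methane | COc1cc(OC)c2c(O)c(Cc3c(O)cc4cc(OC)cc(OC)c4c3O)c(O)cc2c1
A6 | alternative 3 | bis(3-ethoxy-6,8-dimethoxy-4,4-dimethyl-1-oxo-1,4-dihydronaphthalen-2-yl)methane | CCOC1=C(CC2=C(OCC)C(C)(C)c3cc(OC)cc(OC)c3C2=O)C(=O)c2c(OC)cc(OC)cc2C1(C)C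
A7 | alternative 3 | 3,5-dimethoxy-8,8-dimethylbicyclo[4.2.0]octa-1,3,5-trien-7-one | COc1cc(OC)c2C(=O)C(C)(C)c2c1
A8 | alternative 3 | 1,5-diethoxypenta-1,4-diyne | CCOC#CCC#COCC
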